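The flavanone half is disconnected across ring C at O1–C2 and C3–C4. O1 and C4 sit on adjacent carbons of ring A (C8a and C4a), so ring A with C4 is a salicylaldehyde-derived ortho-quinone methide, and the trans C2–C3 unit with its two aryl groups is an (E)-stilbene. One chiral-acid-catalysed [4+2] addition of the O-methyl oxocarbenium ion of a dibenzylated salicylaldehyde to a benzoate-substituted stilbene closes ring C, forms both bonds, sets C2 and C3 and leaves C4 as a methyl ether ready for oxidation. The benzoate ester then carries the flavone (Claisen condensation, cyclodehydration) before a final hydrogenolysis.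

Key step: step 5

Assumption: the catalyst is written as its (R) enantiomer; the sense of induction for this pair of partners is not established, so the enantiomer that delivers the (2R) cycloadduct is the one meant.

Remark on descriptors: in the 4-methoxychroman, C2 outranks C4 at C3, so the cycloadduct that maps onto the (2R,3S)-flavanone is (2R,3R), drawn here as the all-trans 4R epimer (the 4S epimer would serve equally). The spatial arrangement is unchanged, and the label returns to 3S once C4 is a carbonyl carbon.

Remark on order: C4 is oxidised before the acid-mediated flavone closure, because a 4-methoxy group on the 5,7-dialkoxychroman would ionise under acid. 13 and 14 are drawn as 1,3-diketones but should exist as mixtures with their enol and cyclic hemiketal forms.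

**Route**

Step 1
Reactants: 1 2,4,6-trihydroxybenzaldehyde
Product: 2 4,6-bis(benzyloxy)-2-hydroxybenzaldehyde
Conditions: BnBr (2.1 equiv), K2CO3 (2.2 equiv), DMF, 0 °C to rt
Reagents that add atoms: benzyl bromide, BrCc1ccccc1
Why: Williamson ether synthesis that should stop after two benzylations, because the 4-OH (para to the formyl group) and one ortho OH react while the last ortho OH is held in a hydrogen bond to the carbonyl oxygen and is far less nucleophilic.

Step 2
Reactants: 3 methyl 3-formyl-4-hydroxybenzoate
Product: 4 methyl 4-(benzyloxy)-3-formylbenzoate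
Conditions: BnBr (1.2 equiv), K2CO3, DMF, 60 °C
Reagents that add atoms: benzyl bromide, BrCc1ccccc1
Why: Williamson ether synthesis on a phenol made acidic by the ortho formyl and para ester groups, both of which are inert to K2CO3.

Step 3
Reactants: 5 4-(benzyloxy)benzyl chloride
Product: 6 diethyl [4-(benzyloxy)benzyl]phosphonate
Conditions: P(OEt)3 (neat, 3 equiv), 150 °C
Reagents that add atoms: triethyl phosphite, CCOP(OCC)OCC
Why: Michaelis–Arbuzov reaction, in which phosphorus displaces the benzylic chloride and chloride dealkylates the phosphonium salt.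

Step 4
Reactants: 4 methyl 4-(benzyloxy)-3-formylbenzoate; 6 diethyl [4-(benzyloxy)benzyl]phosphonate
Product: 7 methyl 4-(benzyloxy)-3-[(E)-2-[4-(benzyloxy)phenyl]ethenyl]benzoate
Conditions: NaH (1.2 equiv), THF, 0 °C to rt
Reagents that add atoms: none
Why: Horner–Wadsworth–Emmons olefination, in which the benzylic phosphonate carbanion adds reversibly to the aldehyde and the anti adduct collapses fastest, so the (E)-stilbene should result while the methyl ester is left alone.

Step 5
Reactants: 2 4,6-bis(benzyloxy)-2-hydroxybenzaldehyde; 7 methyl 4-(benzyloxy)-3-[(E)-2-[4-(benzyloxy)phenyl]ethenyl]benzoate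
Product: 10 methyl 4-(benzyloxy)-3-[(2R,3R,4R)-5,7-bis(benzyloxy)-2-[4-(benzyloxy)phenyl]-4-methoxy-3,4-dihydro-2H-chromen-3-yl]benzoate, via dimethyl acetal 8 (not isolated), via O-methyl oxocarbenium ion 9 (not isolated)
Conditions: HC(OMe)3 (3 equiv), (R)-3,3'-bis(2,4,6-triisopropylphenyl)-1,1'-binaphthyl-2,2'-diyl N-triflylphosphoramide (10 mol %), 7 (2 equiv), slow addition of 2, CH2Cl2, −30 °C to 0 °C; then Et3N
Reagents that add atoms: trimethyl orthoformate, COC(OC)OC
Why: Proposed new method: the chiral acid should turn 2 and HC(OMe)3 into acetal 8 and then, by loss of methanol, into the O-methyl oxocarbenium ion 9 (the O-protonated form of a 4-methoxy ortho-quinone methide), which stays ion-paired and hydrogen-bonded through its phenol OH to the phosphoramide anion; the stilbene then adds across C4 and the phenol oxygen in an asynchronous inverse-electron-demand hetero-Diels–Alder reaction in which C3–C4 bond formation runs ahead of O1–C2 bond formation. The closest known reaction type is the acid-catalysed [4+2] cycloaddition of salicylaldehyde acetals (made in situ with an orthoformate) and of ortho-quinone methides with styrenes, including enantioselective versions under BINOL-derived phosphoric acid and N-triflylphosphoramide catalysis; a 1,2-diarylethene has not served as the two-carbon partner in the enantioselective variant, hence the label. Ring C is closed as a six-membered ring by the [4+2] cycloaddition itself (in the stepwise limit, by attack of the phenol oxygen on the 4-benzyloxybenzyl cation at C2). C2 and C3 take their trans relationship from the (E)-alkene through suprafacial addition and their absolute configuration from the chiral counter-anion, which blocks one face of the ion-paired oxocarbenium ion, while the methoxy orientation at C4 follows the endo/exo preference and is irrelevant because C4 later becomes a carbonyl carbon. The step needs regioselectivity (O1 to the carbon carrying the 4-benzyloxyphenyl ring), and that carbon supports positive charge best because its para-alkoxy donor is fully available, whereas the alkoxy group of the other ring is engaged in conjugation with its para ester, that ring is twisted by its ortho substituent and the ester sits meta to the alkene carbon. It also needs chemoselectivity for the alkene over Friedel–Crafts attack by the electron-rich ring A, which excess stilbene, slow addition of 2 and low temperature are meant to secure.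

Step 6
Reactants: 11 2',4',6'-trihydroxyacetophenone
Product: 12 1-[2,4-bis(benzyloxy)-6-hydroxyphenyl]ethanone
Conditions: BnBr (2.1 equiv), K2CO3 (2.2 equiv), DMF, rt
Reagents that add atoms: benzyl bromide, BrCc1ccccc1
Why: Williamson ether synthesis that should spare the one ortho OH that is hydrogen-bonded to the acetyl carbonyl, as in step 1.

Step 7
Reactants: 10 methyl 4-(benzyloxy)-3-[(2R,3R,4R)-5,7-bis(benzyloxy)-2-[4-(benzyloxy)phenyl]-4-methoxy-3,4-dihydro-2H-chromen-3-yl]benzoate; 12 1-[2,4-bis(benzyloxy)-6-hydroxyphenyl]ethanone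
Product: 13 1-[2,4-bis(benzyloxy)-6-hydroxyphenyl]-3-{4-(benzyloxy)-3-[(2R,3R,4R)-5,7-bis(benzyloxy)-2-[4-(benzyloxy)phenyl]-4-methoxy-3,4-dihydro-2H-chromen-3-yl]phenyl}propane-1,3-dione
Conditions: NaH (4 equiv), 12 (1.5 equiv), THF, 65 °C; then AcOH, 0 °C
Reagents that add atoms: none
Why: Crossed Claisen condensation in which the phenoxide–enolate dianion of 12 is acylated at carbon by the methyl ester and the equilibrium is pulled through by deprotonation of the 1,3-diketone; 12 should not self-condense because its carbonyl is flanked by two ortho oxygens, and the 4-methoxychroman has no base-sensitive site, so C2 and C3 are safe.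

Step 8
Reactants: 13 the 4-methoxychroman 1,3-diketone
Product: 14 (2R,3S)-5,7-bis(benzyloxy)-2-[4-(benzyloxy)phenyl]-3-{2-(benzyloxy)-5-[3-(2,4-bis(benzyloxy)-6-hydroxyphenyl)-3-oxopropanoyl]phenyl}-2,3-dihydro-4H-chromen-4-one
Conditions: DDQ (2.5 equiv), CH2Cl2/H2O (10:1), 0 °C to rt
Reagents that add atoms: water, O
Why: DDQ oxidation of an electron-rich benzylic methyl ether to the ketone, in which the C4 hydride (activated by the methoxy group and by the three oxygen donors ortho and para on ring A) is abstracted, water adds to the oxocarbenium ion and methanol is lost; C2 is untouched and C3, now alpha to the ketone, should keep or relax to the favoured trans-diequatorial arrangement, its label changing to S only because C4 gains priority.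

Step 9
Reactants: 14 the flavanone 1,3-diketone
Product: 15 (2R,3S)-5,7-bis(benzyloxy)-2-[4-(benzyloxy)phenyl]-3-[2-(benzyloxy)-5-(5,7-bis(benzyloxy)-4-oxo-4H-chromen-2-yl)phenyl]-2,3-dihydro-4H-chromen-4-one
Conditions: HCl (cat., about 1% in MeOH/THF 1:1), 50 °C
Reagents that add atoms: none
Why: Acid-catalysed cyclodehydration that completes the Claisen/Baker–Venkataraman-type flavone synthesis (the phenol closes on the enolised diketone and water is lost to give the aromatic pyranone); dilute methanolic HCl at moderate temperature is a medium in which flavanone C2 centres are expected to hold, and the oxygen on the C3 aryl ring is still benzylated, so it cannot condense with the C4 ketone.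

Step 10
Reactants: 15 the hexabenzyl flavanone–flavone
Product: 16 (2R,3S)-5,7-dihydroxy-3-[2-hydroxy-5-(5,7-dihydroxy-4-oxo-4H-chromen-2-yl)phenyl]-2-(4-hydroxyphenyl)-2,3-dihydro-4H-chromen-4-one (CNP0324936.1)
Conditions: H2 (1 atm), 10% Pd/C, THF/MeOH (1:1), rt
Reagents that add atoms: none
Why: Catalytic hydrogenolysis of six aryl benzyl ethers under neutral conditions, which avoids the base-induced ring opening that would racemise C2; the flavone C2=C3 bond and the conjugated ketones should not be reduced at ambient pressure and temperature.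

**Compound list**

1 | 2,4,6-trihydroxybenzaldehyde | O=Cc1c(O)cc(O)cc1O | starting material
2 | 4,6-bis(benzyloxy)-2-hydroxybenzaldehyde | O=Cc1c(O)cc(OCc2ccccc2)cc1OCc1ccccc1 | intermediate
3 | methyl 3-formyl-4-hydroxybenzoate | COC(=O)c1ccc(O)c(C=O)c1 | starting material
4 | methyl 4-(benzyloxy)-3-formylbenzoate | COC(=O)c1ccc(OCc2ccccc2)c(C=O)c1 | intermediate
5 | 4-(benzyloxy)benzyl chloride | ClCc1ccc(OCc2ccccc2)cc1 | starting material
6 | diethyl [4-(benzyloxy)benzyl]phosphonate | CCOP(=O)(Cc1ccc(OCc2ccccc2)cc1)OCC | intermediate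
7 | methyl 4-(benzyloxy)-3-[(E)-2-[4-(benzyloxy)phenyl]ethenyl]benzoate | COC(=O)c1ccc(OCc2ccccc2)c(/C=C/c2ccc(OCc3ccccc3)cc2)c1 | intermediate
8 | 3,5-bis(benzyloxy)-2-(dimethoxymethyl)phenol (dimethyl acetal of 2, not isolated) | COC(OC)c1c(O)cc(OCc2ccccc2)cc1OCc1ccccc1 | intermediate
9 | O-methyl oxocarbenium ion of 2 (O-protonated 4-methoxy ortho-quinone methide, ion pair with the catalyst anion, not isolated) | C[O+]=Cc1c(O)cc(OCc2ccccc2)cc1OCc1ccccc1 | intermediate
10 | methyl 4-(benzyloxy)-3-[(2R,3R,4R)-5,7-bis(benzyloxy)-2-[4-(benzyloxy)phenyl]-4-methoxy-3,4-dihydro-2H-chromen-3-yl]benzoate (2,3-trans, 3,4-trans) | CO[C@H]1c2c(OCc3ccccc3)cc(OCc3ccccc3)cc2O[C@@H](c2ccc(OCc3ccccc3)cc2)[C@@H]1c1cc(C(=O)OC)ccc1OCc1ccccc1 | intermediate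
11 | 2',4',6'-trihydroxyacetophenone | CC(=O)c1c(O)cc(O)cc1O | starting material
12 | 1-[2,4-bis(benzyloxy)-6-hydroxyphenyl]ethanone | CC(=O)c1c(O)cc(OCc2ccccc2)cc1OCc1ccccc1 | intermediate
13 | 1-[2,4-bis(benzyloxy)-6-hydroxyphenyl]-3-{4-(benzyloxy)-3-[(2R,3R,4R)-5,7-bis(benzyloxy)-2-[4-(benzyloxy)phenyl]-4-methoxy-3,4-dihydro-2H-chromen-3-yl]phenyl}propane-1,3-dione | CO[C@H]1c2c(OCc3ccccc3)cc(OCc3ccccc3)cc2O[C@@H](c2ccc(OCc3ccccc3)cc2)[C@@H]1c1cc(C(=O)CC(=O)c2c(O)cc(OCc3ccccc3)cc2OCc2ccccc2)ccc1OCc1ccccc1 | intermediate
14 | (2R,3S)-5,7-bis(benzyloxy)-2-[4-(benzyloxy)phenyl]-3-{2-(benzyloxy)-5-[3-(2,4-bis(benzyloxy)-6-hydroxyphenyl)-3-oxopropanoyl]phenyl}-2,3-dihydro-4H-chromen-4-one | O=C1c2c(OCc3ccccc3)cc(OCc3ccccc3)cc2O[C@@H](c2ccc(OCc3ccccc3)cc2)[C@@H]1c1cc(C(=O)CC(=O)c2c(O)cc(OCc3ccccc3)cc2OCc2ccccc2)ccc1OCc1ccccc1 | intermediate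
15 | (2R,3S)-5,7-bis(benzyloxy)-2-[4-(benzyloxy)phenyl]-3-[2-(benzyloxy)-5-(5,7-bis(benzyloxy)-4-oxo-4H-chromen-2-yl)phenyl]-2,3-dihydro-4H-chromen-4-one | O=C1c2c(OCc3ccccc3)cc(OCc3ccccc3)cc2O[C@@H](c2ccc(OCc3ccccc3)cc2)[C@@H]1c1cc(-c2cc(=O)c3c(OCc4ccccc4)cc(OCc4ccccc4)cc3o2)ccc1OCc1ccccc1 | intermediate
16 | (2R,3S)-5,7-dihydroxy-3-[2-hydroxy-5-(5,7-dihydroxy-4-oxo-4H-chromen-2-yl)phenyl]-2-(4-hydroxyphenyl)-2,3-dihydro-4H-chromen-4-one (CNP0324936.1) | O=C1c2c(O)cc(O)cc2O[C@@H](c2ccc(O)cc2)[C@@H]1c1cc(-c2cc(=O)c3c(O)cc(O)cc3o2)ccc1O | target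

**Totals**

Total step count: 10.
Longest linear sequence: 7 steps (3 → 4 → 7 → 10 → 13 → 14 → 15 → 16, that is steps 2, 4, 5, 7, 8, 9 and 10).

**Steps most likely to fail**

1. Step 5 (the step marked as a new method). The 1,2-diaryl alkene may add too slowly to the strongly stabilised oxocarbenium ion. The electron-rich ring A may instead attack the cation (Friedel–Crafts oligomerisation). Facial or regiochemical control may be eroded, or the product may lose methanol under the acid.

2. Step 8. Hydride abstraction at C4 may be outpaced by oxidation of the free phenol or enolised diketone. It may also compete with abstraction of the C2 hydrogen, which is a 4-alkoxybenzylic ether position, or the reaction may stall at partial conversion. Fallback, setting out from 10 and returning at 15: carry out the oxidation at the fully protected ester stage with DDQ in dry CH2Cl2/MeOH, so that methanol traps the oxocarbenium ion, to give the 4,4-dimethoxy ketal ester F1. Condense F1 with 12 under the conditions of step 7 to give the ketal 1,3-diketone F2. Treat F2 with the acid of step 9 in the presence of a little water, which should hydrolyse the ketal and close the pyranone in one operation to give 15.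

3. Step 7. C-acylation may be incomplete because the dianion of 12 is aggregated and the ester is deactivated by its para-alkoxy group, so the reaction may stop at starting ester or at O-acylated material. Fallback, setting out from 10 and returning at 13: saponify 10 (LiOH, THF/MeOH/H2O, 50 °C, then AcOH to pH 5–6) to the carboxylic acid F3. Esterify F3 with the phenol of 12 (EDC, DMAP, CH2Cl2, Steglich conditions) to the aryl ester F4. Rearrange F4 with KOtBu in THF (0 °C to rt, then AcOH; Baker–Venkataraman O-to-C acyl shift) to 13.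

**Further compounds**

F1 | step 8 | methyl 4-(benzyloxy)-3-[(2R,3S)-5,7-bis(benzyloxy)-2-[4-(benzyloxy)phenyl]-4,4-dimethoxy-3,4-dihydro-2H-chromen-3-yl]benzoate | COC1(OC)c2c(OCc3ccccc3)cc(OCc3ccccc3)cc2O[C@@H](c2ccc(OCc3ccccc3)cc2)[C@@H]1c1cc(C(=O)OC)ccc1OCc1ccccc1
F2 | step 8 | 1-[2,4-bis(benzyloxy)-6-hydroxyphenyl]-3-{4-(benzyloxy)-3-[(2R,3S)-5,7-bis(benzyloxy)-2-[4-(benzyloxy)phenyl]-4,4-dimethoxy-3,4-dihydro-2H-chromen-3-yl]phenyl}propane-1,3-dione | COC1(OC)c2c(OCc3ccccc3)cc(OCc3ccccc3)cc2O[C@@H](c2ccc(OCc3ccccc3)cc2)[C@@H]1c1cc(C(=O)CC(=O)c2c(O)cc(OCc3ccccc3)cc2OCc2ccccc2)ccc1OCc1ccccc1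
F3 | step 7 | 4-(benzyloxy)-3-[(2R,3R,4R)-5,7-bis(benzyloxy)-2-[4-(benzyloxy)phenyl]-4-methoxy-3,4-dihydro-2H-chromen-3-yl]benzoic acid | CO[C@H]1c2c(OCc3ccccc3)cc(OCc3ccccc3)cc2O[C@@H](c2ccc(OCc3ccccc3)cc2)[C@@H]1c1cc(C(=O)O)ccc1OCc1ccccc1
F4 | step 7 | 2-acetyl-3,5-bis(benzyloxy)phenyl 4-(benzyloxy)-3-[(2R,3R,4R)-5,7-bis(benzyloxy)-2-[4-(benzyloxy)phenyl]-4-methoxy-3,4-dihydro-2H-chromen-3-yl]benzoate | CO[C@H]1c2c(OCc3ccccc3)cc(OCc3ccccc3)cc2O[C@@H](c2ccc(OCc3ccccc3)cc2)[C@@H]1c1cc(C(=O)Oc2cc(OCc3ccccc3)cc(OCc3ccccc3)c2C(C)=O)ccc1OCc1ccccc1
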